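Readings and results were computed on assumed constants.

The time asked, 6.0 min, runs past the last earlier reading at 120 s, and two chemists dispute what that extra time buys.

| flask | substrate | coupling partner | remark | time |
|---|---|---|---|---|
| dusk | 0.27 M | 1 equiv | run made earlier |  |
| winter | 0.80 M | 1 equiv | run made earlier |  |
| Monday's | 0.40 M | 1.00 equiv |  | 6.0 min |
| Wednesday's | 0.40 M | 2.50 equiv |  | 6.0 min |

| run | time / s | double product / % | single product / % | substrate / % |
|---|---|---|---|---|
| dusk | 30.0 | 8.6 | 18.2 | 59.7 |
| dusk | 60.0 | 16.6 | 21.3 | 45.5 |
| dusk | 90.0 | 20.6 | 21.3 | 41.3 |
| dusk | 120 | 22.7 | 22.4 | 36.2 |
| winter | 10.0 | 8.5 | 19.4 | 58.2 |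
| winter | 25.0 | 18.0 | 23.0 | 40.2 |
| winter | 50.0 | 24.0 | 24.6 | 32.3 |
| winter | 120 | 27.2 | 24.4 | 29.3 |

(standard deviation of a reading: 0.5 percentage points)

- the numbers in the tables scatter with a standard deviation of 0.5 percentage points
- a reading or a percentage of single product counts all its forms, free or not

- which of these holds the largest part of the substrate at the end of Monday's (single product / substrate / other mono adduct / double product)
- which of these holds the largest part of the substrate at the end of Wednesday's (single product / substrate / other mono adduct / double product)
- how much double product is there at the end of Wednesday's, in percent of the substrate charged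

The first chemist holds that double product stalls by its nature: in the winter run it gained 3.2 percentage points between 50.0 s and 120 s while single product stood at 24.4 %, so she scales the last reading with the charge and expects about 68.0 % on Wednesday's, with mono adducts beside it.

The second chemist counts partner instead: each mono adduct holds one and double product two, so substrate minus double product, as fractions of the charge, equals a gap plus the partner left, and Wednesday's partner gap −1.50, defined as one minus the equivalents charged, lies below minus one. In the winter run the gap is zero, so he reads the 2.1 points between substrate and double product as partner left, the limiting reagent, and the flat stretch as a shortage of partner. By his count Wednesday's keeps a surplus of 0.500 equiv once both places are filled, and the first dusk reading, taken as second order and lent to the adducts, gives a life of 60.0 s in that surplus, so 6.0 min is 6.00 lives and his reckoning gives 99.8 %.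

The forecast stands on his side, “Substrate therefore stays just above double product” on Monday's, with substrate largest there, double product largest on Wednesday's and a lower 97 %.

Wednesday's ends with 98.3 % double product, the largest part, 1.5 points under his reckoning, and Monday's ends with substrate largest at 32.5 %.

    substrate + coupling partner → single product (k = 0.0570 M⁻¹ s⁻¹)
    substrate + coupling partner → other mono adduct (k = 0.0370 M⁻¹ s⁻¹)
    coupling partner + single product → double product (k = 0.100 M⁻¹ s⁻¹)
    coupling partner + other mono adduct → double product (k = 0.0570 M⁻¹ s⁻¹)
    crystals ⇌ single product, rate k5*(cs5 - [single product]) while solid is left; crystals form when [single product] > cs5 (solubility = 0.120 M, k = 0.400 s⁻¹)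
    coupling partner → decomposed reagent (k = 0.00150 s⁻¹)

The main reason for Wednesday's end is the step from coupling partner and single product: struck out, that flask gives 39.3 % instead of 98.3 %. Wednesday's gap, with partner left and decomposed reagent added, comes to −98.2 % of the charge, and substrate minus double product is −98.2 %. The first chemist's mixture belongs to the neighbour of Wednesday's flask with 0.620 equiv of partner, gap 38.0 %: partner stands at 0 %, double product at 12.1 %, and substrate exceeds double product by 40.6 % of the charge, the gap plus 2.56 % of decomposed reagent.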